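Amounts first: the recipes charged 0.240 M of L against 0.80 M of Q. Each E takes up one L and holds one Q, so the balance of L read: c(L) at the start minus c(L) now equals c(E). L was therefore the limiting reagent of the step L + D → E, and E could hold at most 30.0 % of the Q charged. I called this the L ceiling.

| flask | Q | X | L | remark | time |
|---|---|---|---|---|---|
| delta | 0.80 M | 0.35 M | 0.24 M | run made earlier |  |
| theta | 0.80 M | 1.8 M | 0.24 M | run made earlier |  |
| east | 0.80 M | 2.50 M | 0.240 M |  | 2.5 d |
| north | 0.80 M | 0.500 M | 0.240 M |  | 2.5 d |
| south | 0.80 M | 1.50 M | 0.240 M |  | 2.5 d |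
| west | 0.80 M | 0.800 M | 0.240 M |  | 2.5 d |
| south-east | 0.80 M | 1.20 M | 0.240 M |  | 2.5 d |

- delta (time / h: G / %, Z / %): 2.50: 0.2, 1.0; 5.00: 2.2, 2.0; 8.00: 3.6, 3.9; 15.0: 7.8, 6.7; 30.0: 14.6, 12.0
- theta (time / h: G / %, Z / %): 2.50: 2.5, 1.8; 8.00: 12.0, 8.2; 15.0: 24.0, 12.9; 20.0: 29.3, 14.7; 30.0: 38.4, 17.6

(standard deviation of a reading: 0.3 percentage points)

* the flasks by share of G in all that became G or Z or E, highest first, at 2.5 d (east / north / south / west / south-east)
* the share of G in all that became G or Z or E of the flask you put first, at 2.5 d
* the share of G in all that became G or Z or E of the flask you put last, at 2.5 d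

- percentages count the Q that a species holds: one Z counts as two
- steps that have been proposed: Q + X -> D; D -> G; Q + D -> Z; 2 X -> J; L + D -> E

Neither run measured E, so I used the ceiling to bracket the share of G, which is G/(G + Z + E). The share had to lie between a floor, G/(G + Z + ceiling), and a roof, G/(G + Z). At the last reading, 30.0 h, the theta run read between 44.7 % and 68.6 %, and the delta run between 25.8 % and 54.9 %. Going from 0.35 M to 1.8 M of X, Z gained less than G did, and both ends of the bracket rose.

My decision for the next run was to charge 2.50 M of X, the east recipe, and to leave Q and L as they stood. I expected the flasks to rank by their charge of X, with east inside the theta bracket and north inside the delta bracket. The forecast gave east > south > south-east > west > north, with east at 56 % and north at 49 %, on the ground that “more X means a higher share”. The simulation gave east > south > south-east > west > north, with east at 60.8 % and north at 47.7 %.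

    Q + X → D (k = 0.100 L mol⁻¹ h⁻¹)
    D → G (k = 0.0620 h⁻¹)
    Q + D → Z (k = 0.0440 L mol⁻¹ h⁻¹)
    2 X → J (k = 0.0590 L mol⁻¹ h⁻¹)
    L + D → E (k = 0.110 L mol⁻¹ h⁻¹)

In east at 2.50 d, G stood at 52.9 % and Z at 18.3 %, which put the floor at 52.3 %. E, at 15.8 %, stayed below the ceiling, with 47 % of the L left. The neighbour of east charged with 0.14 M of L had a ceiling of 17.5 %. In that neighbour G came to 57.7 % and Z to 19.4 %, so its floor stood at 61.0 %, higher than east's. Its E reached 9.79 %, and its share of G was 66.4 %.

The earlier runs and the new flask are simulated for an exercise; the scatter is artificial.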